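## The problem

Target 14 is a bibenzyl whose ring A is a fully substituted benzene. C1 carries the Ca–Cb ethylene bridge to the 3-methoxyphenyl ring B, C2, C4 and C6 each carry a 4-hydroxybenzyl group, C3 a free hydroxyl and C5 a methoxy group. No ring has to be built and the molecule has no stereocenter, so the task is to place six different groups around one benzene ring and to make four aryl–CH2 bonds at carbons that each stand between two neighbours. The two ring A oxygens must be told apart (C3 free, C5 methylated), and the methyl ethers on rings A and B must outlive whatever unmasks the four phenols. The compound is sensitive in two ways: the phenols make it oxidisable, and the three 4-hydroxybenzyl–aryl bonds belong to electron-rich diarylmethanes that strong acid can reopen by ipso protonation, so the end of the route must be neutral. The most hindered bond is C1–Ca, because C1 lies between the C2 and C6 benzyl groups, and any method that has to bring a transition metal onto C1 is at a disadvantage. Two features help: C2, C4 and C6 are exactly the positions ortho and para to the two oxygens, so a 3,5-dioxygenated ring can be benzylated position by position until none is left, and the end point is the same whatever the order. And C1 bears precisely a two-carbon link to ring B, so a vinyl unit can be inserted between C1, delivered as a nucleophile on boron, and ring B, delivered as an electrophile; the one stereocenter this creates (Ca while it bears boron) is erased in the next step.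

## Retrosynthesis

**14 from 13.** The four phenolic O–H bonds are traced back to O–benzyl bonds. Benzyl is the only common phenol mask that comes off under neutral conditions that leave the two methyl ethers and the three diarylmethane links alone. All four are removed in one operation, so the protected compound 13 costs a single step. The forward reaction only has to reach the C3 ether, which is buried between two benzyl arms.

**13 from 12.** The Ca–H bond is traced back to a Ca–B bond. The boron in 12 is the trace left by the bond-forming step. Because Ca is benzylic, the C–B bond can be replaced by C–H without touching anything else. The step removes the only stereocenter of the route, so 12 can be racemic.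

**12 from 6, 9 and 8.** Two bonds are cut at once, C1–Ca and Cb–C(ring B), which takes out the whole bridge and ring B. The neighbouring single cuts are weaker. Cutting only C1–Ca means coupling an alkylmetal or an alkyne with bromide 6, which requires palladium to insert at, or transmetalate to, a carbon with two ortho benzyl groups. Cutting Ca–Cb means a benzyl–benzyl coupling next to three other benzylic positions. In the three-component cut C1 acts only as a carbanion: bromide 6 becomes aryllithium 10, which adds to the vinyl boronic ester 9 to give boronate 11, and palladium enters through the unhindered triflate 8. The forward reaction must generate 10 without proton transfer from the flanking CH2 groups, and the 1,2-shift of ring A must outrun direct transfer of a group from boron to palladium.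

**6 from 5.** The C3 O–benzyl bond is cut. The hydroxyl is kept free through the ring alkylations because it is the smallest and strongest donor ring A can carry. It is capped only when every ring carbon is blocked, so that the etherification has no C-alkylation to compete with. Phenol 5 is simpler than 6 by one benzyl group. The forward reaction has to alkylate an oxygen that stands between two benzyl arms.

**5 from 4 and 2.** The C4–CH2 bond is cut. C4 lies between the two oxygens, the position of a 1,3-dioxygenated ring that electrophiles reach last, so it is the natural final carbon to be filled and the first arm to be removed in the backward direction. The three arms are taken off one at a time and not all together. Each forward step then meets one equivalent of benzylic alcohol 2 with one equivalent of ring A, the cation is never in excess over the ring that should capture it, and only this last alkylation needs forcing conditions. Phenol 4 has one ring hydrogen left. The forward reaction must close a hexasubstituted ring before the cation is consumed by the pendant benzyloxyphenyl rings.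

**4 from 3 and 2.** The C2–CH2 bond is cut. C2 and C6 are the two bromine-flanked positions, each para to one oxygen and ortho to the other, and they are the fast sites of the ring. Which of the two arms is removed here and which in the next cut is immaterial, because the forward sequence fills both before C4. Precursor 3 carries a single arm. The forward reaction asks only that the alkylation stay on ring A.

**3 from 1 and 2.** The C6–CH2 bond is cut, which leads to phenol 1 and alcohol 2. Phenol 1 already contains the C3/C5 oxygen differentiation and the C1 handle, so nothing about ring A has to be constructed. Its bromine-bearing carbon is meta to both donors and is the least likely site of ipso attack. The forward reaction need not choose between C6 and C2 or stop cleanly after one alkylation, since every C-benzylated product converges on 5.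

**8 from 7.** The S–O bond of the triflate is cut, leading to phenol 7. Triflate rather than halide is chosen as the ring B leaving group so that no halide ion enters the catalytic step.

## Roads not taken

**Alternative 1:** Ring A is cut at C4–C5 and C5–C6, with C5 supplied by carbon monoxide A3. In the forward sense the racemic (E)-3-pivaloyloxy-1,4-enyne A2 is exposed to [Rh(CO)2Cl]2, a monovalent rhodium carbonyl complex, under A3. A 1,2-acyloxy shift would give a rhodium carbene, insertion of A3 a dienylketene, and six-electron closure the phenol A1 with the C3 oxygen as pivalate and the C5 oxygen free.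
- Merits: the two oxygens are differentiated by construction, and no bond has to be made to an already crowded arene.
- Weak points: the alkyne of A2 is internal and benzyl-terminated, and for such propargylic esters the 1,3-acyloxy shift to an allenyl ester competes with the required 1,2-shift. A2 itself needs a multi-step assembly with control of a trisubstituted alkene and three isomerisation-prone benzylic or skipped positions. After A1 three further operations remain (methylation of the hindered C5 hydroxyl, ester cleavage, hydrogenolysis).
- Comparison: this road is better in that it depends neither on repeated Friedel–Crafts alkylation nor on an aryllithium next to acidic CH2 groups. The chosen plan sets against it a ring A that is bought rather than built, four simple commercial starting materials and a shorter sequence of simpler steps.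

**Alternative 2:** Three bonds around C1 are cut together, C2–CH2, C6–CH2 and C1–Ca. Forward, aryl iodide A5, two equivalents of 4-benzyloxybenzyl bromide A6 and 3-methoxystyrene A7 would combine under Pd(OAc)2 and a triarylphosphine with norbornene A8 as transient mediator. Two ortho C–H alkylations and a terminating Heck reaction would give the (E)-stilbene A4, whose hydrogenation would coincide with debenzylation.
- Merits: this is the most convergent plan on paper, three skeletal bonds in one step, and it is modular in the benzyl groups.
- Weak points: both ortho C–H bonds of A5 are buttressed, C2 by the C3 acetal oxygen and C6 by the C5 methoxy group, and palladacycle formation next to a meta substituent is the known limit of this chemistry. A6 adds directly to zerovalent palladium and can benzylate A7 or homocouple. The terminating Heck step must occur at an arylpalladium with two new ortho benzyl groups. A5 needs its own regioselective monobenzylation at C4, oxygen differentiation and iodination.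
- Comparison: if it worked, its length would be similar to that of the chosen route, and it is better in convergence. The chosen plan sets against it that its ring benzylations follow the innate nucleophilicity of ring A rather than C–H activation at crowded sites, and that palladium never has to sit on C1.

**Alternative 3:** Ring A is cut at C4–C5 and C1–C6. Forward, the fully substituted 2-pyrone A10 and the 1-methoxyalkyne A11 would undergo inverse-demand [4+2] cycloaddition, and loss of carbon dioxide A12 from the bridged lactone would give the arene A9 with an aroyl group at C4.
- Merits: the polarity matches, since the nucleophilic benzyl-bearing alkyne carbon bonds to pyrone C6 and the methoxy-bearing carbon to the acylated C3. The C5 methoxy group arrives in place, and extrusion of A12 makes the step irreversible.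
- Weak points: A10 carries four substituents and a donor alkoxy group at its C4, which lowers its electrophilicity and raises the temperature needed. A11 has a benzylic propargylic CH2 and isomerises readily to an allenyl ether. A10 and A11 each need several steps. The C4 ketone of A9, flanked by the C3 and C5 oxygens, must still be reduced to CH2.
- Comparison: this road gives full positional control of ring A by construction and avoids organolithium chemistry, which is a real advantage. The chosen plan sets against it simple starting materials and the absence of any late deoxygenation.

Key step: step 6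

Remark: boronate 12 is drawn without configuration at Ca because an achiral ligand gives the racemate and this center is removed in step 7; the target has no stereocenter.

Remark: the first benzylation is written at C6, para to the hydroxyl; attack at C2 would give an isomer of 3 that step 2 converts into the same compound 4, so nothing downstream depends on this assignment.

## Route

Step 1
Reactants: 1 3-bromo-5-methoxyphenol; 2 4-benzyloxybenzyl alcohol
Product: 3 4-(4-benzyloxybenzyl)-3-bromo-5-methoxyphenol
Conditions: Sc(OTf)3 (cat.), MeNO2, rt, slow addition of 2 (1.0 equiv); crude product taken on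
Reagents that add atoms: none
Why: Friedel–Crafts benzylation: the Lewis acid ionises 2 to a 4-alkoxybenzyl cation, which is captured by the doubly oxygen-activated ring of 1 at a bromine-flanked carbon that is para to one oxygen and ortho to the other, written here as C6. Ring A is far more nucleophilic than the monoalkoxy rings of 2, and neither regio- nor mono-selectivity is demanded, because the C2 isomer and any doubly benzylated material lie on the same path to 4 and 5.

Step 2
Reactants: 3 4-(4-benzyloxybenzyl)-3-bromo-5-methoxyphenol; 2 4-benzyloxybenzyl alcohol
Product: 4 2,4-bis(4-benzyloxybenzyl)-3-bromo-5-methoxyphenol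
Conditions: Sc(OTf)3 (cat.), MeNO2, 40 °C, slow addition of 2 (1.0 equiv); crude product taken on
Reagents that add atoms: none
Why: Second Friedel–Crafts benzylation at C2, the remaining bromine-flanked carbon, which is para to the methoxy group and ortho to the hydroxyl; C4, between the two oxygens, is the slowest site of a 1,3-dioxygenated ring and is left for step 3. Any C2-benzylated isomer carried over from step 1 reacts at C6 and gives the same compound 4.

Step 3
Reactants: 4 2,4-bis(4-benzyloxybenzyl)-3-bromo-5-methoxyphenol; 2 4-benzyloxybenzyl alcohol
Product: 5 2,4,6-tris(4-benzyloxybenzyl)-3-bromo-5-methoxyphenol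
Conditions: Sc(OTf)3 (cat.), MeNO2, 60 °C, slow addition of 2 (1.3 equiv)
Reagents that add atoms: none
Why: Third Friedel–Crafts benzylation at C4, the only ring carbon of 4 that still bears hydrogen and one that is ortho to both oxygen donors; the bromine-bearing carbon is meta to both donors and is not attacked. O-Benzylated by-products re-ionise under the Lewis acid and funnel to the C-alkylated product.

Step 4
Reactants: 5 2,4,6-tris(4-benzyloxybenzyl)-3-bromo-5-methoxyphenol
Product: 6 1-benzyloxy-3-bromo-5-methoxy-2,4,6-tris(4-benzyloxybenzyl)benzene
Conditions: BnBr, K2CO3, DMF, 60 °C
Reagents that add atoms: benzyl bromide, BrCc1ccccc1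
Why: Williamson etherification of a 2,6-disubstituted phenol; the phenoxide oxygen remains accessible and every ring carbon is blocked, so only O-alkylation can occur.

Step 5
Reactants: 7 3-methoxyphenol
Product: 8 3-methoxyphenyl trifluoromethanesulfonate
Conditions: Tf2O, pyridine, CH2Cl2, 0 °C
Reagents that add atoms: trifluoromethanesulfonic anhydride, O=S(=O)(OS(=O)(=O)C(F)(F)F)C(F)(F)F
Why: Standard O-sulfonylation of a phenol; it gives a halide-free electrophile for the coupling.

Step 6
Reactants: 6 1-benzyloxy-3-bromo-5-methoxy-2,4,6-tris(4-benzyloxybenzyl)benzene; 9 vinylboronic acid pinacol ester; 8 3-methoxyphenyl trifluoromethanesulfonate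
Product: 12 racemic 2-[1-(3-benzyloxy-5-methoxy-2,4,6-tris(4-benzyloxybenzyl)phenyl)-2-(3-methoxyphenyl)ethyl]-4,4,5,5-tetramethyl-1,3,2-dioxaborolane, via ring A aryllithium 10 (not isolated), via lithium vinylboronate complex 11 (not isolated)
Conditions: n-BuLi (0.98 equiv), THF, −78 °C, 10 min; 9, −78 °C to rt; volatiles removed in vacuo; then 8, Pd(OAc)2 (cat.), Fe(C5H4PCy2)2 [1,1'-bis(dicyclohexylphosphino)ferrocene] (cat.), THF, 60 °C
Reagents that add atoms: none
Why: Bromine–lithium exchange at −78 °C gives aryllithium 10, which is trapped at once by 9 as the four-coordinate boronate 11 before it can abstract a diarylmethane proton. Zerovalent palladium inserts into the C–O bond of triflate 8 to give a cationic aryl divalent palladium species that binds the vinyl group of 11. Ring A then shifts from boron to Ca anti to palladium as the Pd–Cb bond forms (1,2-metallate shift), and reductive elimination joins Cb to ring B and returns zerovalent palladium. The closest known reaction type is the palladium-catalysed conjunctive cross-coupling of vinylboron ate complexes with aryl triflates, in which electron-rich aryl groups migrate well; a migrating aryl with two ortho substituents is the extension asked of it here. No ring is closed. Ca becomes a stereocenter, formed racemic because the ferrocenyl bisphosphine is achiral, and since step 7 replaces boron by hydrogen no control element is needed. The selectivity required is metallate shift over direct boron-to-palladium transfer of vinyl or aryl and over beta-hydride loss from the alkylpalladium: the two ortho benzyl groups retard aryl transfer and are relieved of strain as boron returns to three-coordination, palladium stays cationic and alkene-bound because no halide salt is present (the exchange by-product is a volatile alkyl bromide removed before catalysis), and the wide-bite-angle ligand speeds reductive elimination.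

Step 7
Reactants: 12 racemic 2-[1-(3-benzyloxy-5-methoxy-2,4,6-tris(4-benzyloxybenzyl)phenyl)-2-(3-methoxyphenyl)ethyl]-4,4,5,5-tetramethyl-1,3,2-dioxaborolane
Product: 13 1-benzyloxy-5-methoxy-3-[2-(3-methoxyphenyl)ethyl]-2,4,6-tris(4-benzyloxybenzyl)benzene
Conditions: TBAF·3H2O, toluene, 90 °C
Reagents that add atoms: none
Why: Fluoride-promoted protodeboronation of a secondary benzylic pinacol boronate: fluoride forms the boron ate complex and the benzylic C–B bond is protonated by the water of hydration. Benzyl and methyl ethers are inert to these conditions.

Step 8
Reactants: 13 1-benzyloxy-5-methoxy-3-[2-(3-methoxyphenyl)ethyl]-2,4,6-tris(4-benzyloxybenzyl)benzene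
Product: 14 2,4,6-tris(4-hydroxybenzyl)-3-methoxy-5-[2-(3-methoxyphenyl)ethyl]phenol (target)
Conditions: H2 (1 atm), Pd/C, EtOAc–MeOH, rt
Reagents that add atoms: none
Why: Catalytic hydrogenolysis of four aryl benzyl ethers under neutral conditions; diarylmethane and bibenzyl C–C bonds and aryl methyl ethers are not cleaved at room temperature and atmospheric pressure.

## Compound list

1 | 3-bromo-5-methoxyphenol | COc1cc(O)cc(Br)c1 | starting material
2 | 4-benzyloxybenzyl alcohol | OCc1ccc(OCc2ccccc2)cc1 | starting material
3 | 4-(4-benzyloxybenzyl)-3-bromo-5-methoxyphenol | COc1cc(O)cc(Br)c1Cc1ccc(OCc2ccccc2)cc1 | intermediate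
4 | 2,4-bis(4-benzyloxybenzyl)-3-bromo-5-methoxyphenol | COc1cc(O)c(Cc2ccc(OCc3ccccc3)cc2)c(Br)c1Cc1ccc(OCc2ccccc2)cc1 | intermediate
5 | 2,4,6-tris(4-benzyloxybenzyl)-3-bromo-5-methoxyphenol | COc1c(Cc2ccc(OCc3ccccc3)cc2)c(O)c(Cc2ccc(OCc3ccccc3)cc2)c(Br)c1Cc1ccc(OCc2ccccc2)cc1 | intermediate
6 | 1-benzyloxy-3-bromo-5-methoxy-2,4,6-tris(4-benzyloxybenzyl)benzene | COc1c(Cc2ccc(OCc3ccccc3)cc2)c(OCc2ccccc2)c(Cc2ccc(OCc3ccccc3)cc2)c(Br)c1Cc1ccc(OCc2ccccc2)cc1 | intermediate
7 | 3-methoxyphenol | COc1cccc(O)c1 | starting material
8 | 3-methoxyphenyl trifluoromethanesulfonate | COc1cccc(OS(=O)(=O)C(F)(F)F)c1 | intermediate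
9 | vinylboronic acid pinacol ester | C=CB1OC(C)(C)C(C)(C)O1 | starting material
10 | [3-benzyloxy-5-methoxy-2,4,6-tris(4-benzyloxybenzyl)phenyl]lithium | COc1c(Cc2ccc(OCc3ccccc3)cc2)c(OCc2ccccc2)c(Cc2ccc(OCc3ccccc3)cc2)c([Li])c1Cc1ccc(OCc2ccccc2)cc1 | intermediate (not isolated)
11 | lithium [3-benzyloxy-5-methoxy-2,4,6-tris(4-benzyloxybenzyl)phenyl](vinyl)(pinacolato)borate | [Li+].C=C[B-]1(OC(C)(C)C(C)(C)O1)c1c(Cc2ccc(OCc3ccccc3)cc2)c(OCc2ccccc2)c(Cc2ccc(OCc3ccccc3)cc2)c(OC)c1Cc1ccc(OCc2ccccc2)cc1 | intermediate (not isolated)
12 | racemic 2-[1-(3-benzyloxy-5-methoxy-2,4,6-tris(4-benzyloxybenzyl)phenyl)-2-(3-methoxyphenyl)ethyl]-4,4,5,5-tetramethyl-1,3,2-dioxaborolane | COc1cccc(CC(B2OC(C)(C)C(C)(C)O2)c2c(Cc3ccc(OCc4ccccc4)cc3)c(OCc3ccccc3)c(Cc3ccc(OCc4ccccc4)cc3)c(OC)c2Cc2ccc(OCc3ccccc3)cc2)c1 | intermediate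
13 | 1-benzyloxy-5-methoxy-3-[2-(3-methoxyphenyl)ethyl]-2,4,6-tris(4-benzyloxybenzyl)benzene | COc1cccc(CCc2c(Cc3ccc(OCc4ccccc4)cc3)c(OCc3ccccc3)c(Cc3ccc(OCc4ccccc4)cc3)c(OC)c2Cc2ccc(OCc3ccccc3)cc2)c1 | intermediate
14 | 2,4,6-tris(4-hydroxybenzyl)-3-methoxy-5-[2-(3-methoxyphenyl)ethyl]phenol | COc1cccc(CCc2c(Cc3ccc(O)cc3)c(O)c(Cc3ccc(O)cc3)c(OC)c2Cc2ccc(O)cc2)c1 | target

## Step count and least certain steps

Total: 8 steps. Longest linear sequence: 7 steps (steps 1, 2, 3, 4, 6, 7, 8); step 5 is a one-step side branch.

**Step 6 (key step).** Three processes could defeat it. Aryllithium 10 may be quenched by proton transfer from a diarylmethane CH2, or be captured too slowly by 9 because of crowding, which would end in protodebromination. During catalysis, the vinyl group of 11 may transfer directly from boron to palladium, because the crowded boron resists the geometry needed for the 1,2-shift. Traces of bromide may inhibit the cationic palladium intermediate; adding a triflate salt such as KOTf to precipitate halide is the first adjustment. The fallback abandons boron chemistry and goes by formylation, olefination and hydrogenation. From 6, the same cold bromine–lithium exchange is followed by quenching with N,N-dimethylformamide, a small electrophile, to give 3-benzyloxy-5-methoxy-2,4,6-tris(4-benzyloxybenzyl)benzaldehyde F1. Horner–Wadsworth–Emmons olefination of F1 with commercial diethyl (3-methoxybenzyl)phosphonate and KOtBu in THF should give 1-benzyloxy-5-methoxy-3-[(E)-2-(3-methoxyphenyl)ethenyl]-2,4,6-tris(4-benzyloxybenzyl)benzene F2. Hydrogenation of F2 over Pd/C saturates the alkene and removes the four benzyl ethers in one operation. The fallback returns to the route at 14 and bypasses 12 and 13.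

**Step 3.** The third alkylation, which makes the hexasubstituted ring, may stall at C4. Meanwhile the cation from 2 may be consumed by self-condensation or by attack on the pendant benzyloxyphenyl rings, and acid-mediated benzyl transfer may scramble the arms. The same side reactions act in steps 1 and 2, where ring A is more open and they matter less. The fallback replaces innate electrophilic benzylation by halogenation and cross-coupling and also stands in for steps 1, 2 and 4. From 1, iodination at all three free positions (I2, NaHCO3, aqueous THF) should give 3-bromo-2,4,6-triiodo-5-methoxyphenol F3. O-Benzylation (BnBr, K2CO3, DMF) converts F3 into 1-benzyloxy-3-bromo-2,4,6-triiodo-5-methoxybenzene F4. A threefold Negishi coupling of F4 follows, with 4-benzyloxybenzylzinc chloride F5 (from commercial 4-benzyloxybenzyl chloride, Zn dust and LiCl in THF) under Pd(OAc)2 and SPhos. It relies on the faster insertion of palladium into C–I than into C–Br and delivers 6, where the fallback rejoins the route, bypassing 3, 4 and 5.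

**Step 7.** Fluoride may add only slowly to the boron of 12, which is shielded by the two ortho benzyl groups. The developing benzylic carbanion is also poorly stabilised by an electron-rich ring that is twisted out of conjugation, so protodeboronation may be incomplete. The fallback goes through oxygen instead. From 12, oxidation with NaBO3·4H2O in THF–water should give racemic 1-[3-benzyloxy-5-methoxy-2,4,6-tris(4-benzyloxybenzyl)phenyl]-2-(3-methoxyphenyl)ethanol F6. Syn-dehydration of F6 with the Burgess reagent in warm toluene avoids a free benzylic cation and gives the stilbene 1-benzyloxy-5-methoxy-3-[(E)-2-(3-methoxyphenyl)ethenyl]-2,4,6-tris(4-benzyloxybenzyl)benzene F2, the same compound as in the fallback to step 6. Hydrogenation of F2 over Pd/C returns to the route at 14, bypassing 13.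

**Step 8.** Hydrogenolysis of the C3 benzyl ether, which is buried between two benzyl arms, may be slow. The catalyst may also be poisoned by ammonium or boron residues carried over from step 7, leaving partly protected material. The fallback changes the mechanism of deprotection. From 13, BCl3 with pentamethylbenzene as cation scavenger in CH2Cl2 at −78 °C cleaves aryl benzyl ethers while sparing aryl methyl ethers. The low temperature and the scavenger protect the diarylmethane links, and the reaction gives 14 directly without new intermediates.

## Further compounds

F1 | step 6 | 3-benzyloxy-5-methoxy-2,4,6-tris(4-benzyloxybenzyl)benzaldehyde | COc1c(Cc2ccc(OCc3ccccc3)cc2)c(OCc2ccccc2)c(Cc2ccc(OCc3ccccc3)cc2)c(C=O)c1Cc1ccc(OCc2ccccc2)cc1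
F2 | step 6 | 1-benzyloxy-5-methoxy-3-[(E)-2-(3-methoxyphenyl)ethenyl]-2,4,6-tris(4-benzyloxybenzyl)benzene | COc1cccc(/C=C/c2c(Cc3ccc(OCc4ccccc4)cc3)c(OCc3ccccc3)c(Cc3ccc(OCc4ccccc4)cc3)c(OC)c2Cc2ccc(OCc3ccccc3)cc2)c1
F3 | step 3 | 3-bromo-2,4,6-triiodo-5-methoxyphenol | COc1c(I)c(O)c(I)c(Br)c1I
F4 | step 3 | 1-benzyloxy-3-bromo-2,4,6-triiodo-5-methoxybenzene | COc1c(I)c(OCc2ccccc2)c(I)c(Br)c1I
F5 | step 3 | 4-benzyloxybenzylzinc chloride | Cl[Zn]Cc1ccc(OCc2ccccc2)cc1
F6 | step 7 | racemic 1-[3-benzyloxy-5-methoxy-2,4,6-tris(4-benzyloxybenzyl)phenyl]-2-(3-methoxyphenyl)ethanol | COc1cccc(CC(O)c2c(Cc3ccc(OCc4ccccc4)cc3)c(OCc3ccccc3)c(Cc3ccc(OCc4ccccc4)cc3)c(OC)c2Cc2ccc(OCc3ccccc3)cc2)c1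
F0 | step 8 | none | none
A1 | alternative 1 | 3-hydroxy-5-[2-(3-methoxyphenyl)ethyl]-2,4,6-tris(4-benzyloxybenzyl)phenyl pivalate | COc1cccc(CCc2c(Cc3ccc(OCc4ccccc4)cc3)c(OC(=O)C(C)(C)C)c(Cc3ccc(OCc4ccccc4)cc3)c(O)c2Cc2ccc(OCc3ccccc3)cc2)c1
A2 | alternative 1 | racemic (E)-1,7-bis(4-benzyloxyphenyl)-4-(4-benzyloxybenzyl)-3-[2-(3-methoxyphenyl)ethyl]hept-2-en-5-yn-4-yl pivalate | COc1cccc(CC/C(=C\Cc2ccc(OCc3ccccc3)cc2)C(Cc2ccc(OCc3ccccc3)cc2)(OC(=O)C(C)(C)C)C#CCc2ccc(OCc3ccccc3)cc2)c1
A3 | alternative 1 | carbon monoxide | [C-]#[O+]
A4 | alternative 2 | 1-methoxy-3-(methoxymethoxy)-5-[(E)-2-(3-methoxyphenyl)ethenyl]-2,4,6-tris(4-benzyloxybenzyl)benzene | COc1cccc(/C=C/c2c(Cc3ccc(OCc4ccccc4)cc3)c(OCOC)c(Cc3ccc(OCc4ccccc4)cc3)c(OC)c2Cc2ccc(OCc3ccccc3)cc2)c1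
A5 | alternative 2 | 2-(4-benzyloxybenzyl)-5-iodo-1-methoxy-3-(methoxymethoxy)benzene | COCOc1cc(I)cc(OC)c1Cc1ccc(OCc2ccccc2)cc1
A6 | alternative 2 | 4-benzyloxybenzyl bromide | BrCc1ccc(OCc2ccccc2)cc1
A7 | alternative 2 | 3-methoxystyrene | C=Cc1cccc(OC)c1
A8 | alternative 2 | norbornene | C1=CC2CCC1C2
A9 | alternative 3 | [2-benzyloxy-6-methoxy-4-[2-(3-methoxyphenyl)ethyl]-3,5-bis(4-benzyloxybenzyl)phenyl](4-benzyloxyphenyl)methanone | COc1cccc(CCc2c(Cc3ccc(OCc4ccccc4)cc3)c(OCc3ccccc3)c(C(=O)c3ccc(OCc4ccccc4)cc3)c(OC)c2Cc2ccc(OCc3ccccc3)cc2)c1
A10 | alternative 3 | 4-benzyloxy-3-(4-benzyloxybenzoyl)-5-(4-benzyloxybenzyl)-6-[2-(3-methoxyphenyl)ethyl]-2H-pyran-2-one | O=C1OC(CCc2cccc(OC)c2)=C(Cc2ccc(OCc3ccccc3)cc2)C(OCc2ccccc2)=C1C(=O)c1ccc(OCc2ccccc2)cc1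
A11 | alternative 3 | 1-benzyloxy-4-(3-methoxyprop-2-yn-1-yl)benzene | COC#CCc1ccc(OCc2ccccc2)cc1
A12 | alternative 3 | carbon dioxide | O=C=O
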